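## Structural features

The target is a flavan-3-ol. A benzene ring A is fused to a dihydropyran ring C (O1, C2, C3, C4, C4a, C8a), the catechol ring B sits on C2, and two identical galloyl esters sit on the secondary oxygen at C3 and on the phenolic oxygen at C5. The only stereocentres are the neighbours C2 and C3, both R, so the aryl group and the acyloxy group are cis on ring C. This is the less stable arrangement; the 2,3-trans isomer is favoured whenever C2 can equilibrate. C2 is a benzylic ether carbon para to an oxygen of ring B, so a leaving group on its oxygen invites ionisation, and once the 4'-hydroxyl is free, base can open ring C through a quinone methide. The aryl ester at O5 is an activated ester and the nine free phenols (eight of them in catechol or pyrogallol arrays) are sensitive to base and air, so the last step has to be a neutral global deprotection. The real difficulty is the set of three oxygens on alternate carbons of ring A (C8a, C5, C7), which must end in three different states: ring ether O1, galloyl ester O5 and free phenol O7. The second task is the cis relation at C2/C3. The key step uses this 1,3,5-pattern: C4–C4a≡C5–O is read as a siloxyalkyne and C6–C7(O)–C8–C8a(=O) as a 3-alkoxy vinylketene, so ring A is born with a phenol on C8a, a silyl ether on C5 and a benzyl ether on C7.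

## Logic of the disconnections

27 ⇒ 26. The nine benzyl–oxygen bonds are cut last. Hydrogenolysis is neutral, which the aryl ester at O5 and the free polyphenol require, and one kind of group then masks every phenol that ends free. The demand is that no earlier step may touch benzyl ethers and that 26 holds no other reducible group.

26 ⇒ 24 + 25. The two ester C–O bonds at O3 and O5 are cut together. The acyl groups are identical, so one operation installs both, and the problem shrinks to a diol and one acid. The forward step needs O3 and O5 to be the only free hydroxyls, which means O7 must already differ from O5.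

24 ⇒ 23. The O3–Si and O5–Si bonds are cut. Both are fluoride-labile, so one operation frees exactly the two oxygens that will carry gallate. The demand is that the two silyl groups survive ring closure.

23 ⇒ 22. The O1–C2 bond of ring C is cut, to be formed with inversion at C2. This turns the strained cis relation in the ring into an anti relation in an open chain, which an erythro epoxy alcohol supplies directly. The forward step must be a clean displacement at an electron-rich benzylic carbon, and O3 must be blocked so that O1 is the only nucleophile and C2 the only activated carbon.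

22 ⇒ 21. The O2–Si bond is cut. The demand is a silyl group at O2 that leaves under conditions sparing the alkyl silyl ether at O3 and the aryl silyl ether at O5.

21 ⇒ 13 + 16. The bonds C4a–C8a and C5–C6 are cut (C8–C8a is broken and re-formed on the way), which removes ring A altogether. The reason is that the three ring A oxygens then arise in three different forms with no protecting-group differentiation. The gain is an acyclic chiral alkyne and a four-carbon ketene precursor. The forward step needs regiocontrol from the polarity of the alkyne and a side chain that tolerates neutral heating.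

16 ⇒ 14 + 15. The enol ether C–O bond is cut, because the O7 substituent must be removable by hydrogenolysis and the ethyl enol ether is the available form. The forward exchange must not open the strained ring.

13 ⇒ 10. The C5–O bond and the O–Si bond are cut, taking the oxygen off the alkyne terminus. A terminal alkyne is far easier to carry and to make than an ynol ether. The forward step needs an electrophilic oxygen source for the acetylide and O-selective silylation of the ynolate, with base-stable groups elsewhere.

10 ⇒ 9 ⇒ 8. The alkyne C–Si bond and the O3–Si bond are cut. These are protecting-group operations that leave one free secondary alcohol next to a silylated one. The demand is that the silyl group on O2 neither migrates nor falls off.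

8 ⇒ 5 + 6. The C4–C4a bond is cut. C4 is the terminal carbon of an epoxide, so C3 keeps its configuration and C3–O appears as the free alcohol. The forward step must attack only the CH2 terminus and must not ionise the benzylic silyl ether.

5 ⇒ 4 ⇒ 3. The O2–Si bond is cut, and then the epoxide oxygen is taken off the terminal alkene. A Sharpless kinetic resolution sets C2 by choosing one enantiomer and C3 by face selection in one operation. The cost is that at most half of 3 is used, and the reaction must be stopped near half conversion.

3 ⇒ 1 + 2. The C2–C3 bond is cut to an aldehyde and a vinyl nucleophile, both commercial. No selectivity is asked of this step.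

## Other disconnections considered

Alternative 1: The cut is at C4–C3 and O1–C2. In the forward sense, salicyl alcohol A2 would lose water under a chiral phosphoric acid to an ortho-quinone methide, which would add across the (Z)-enol gallate A3 to give A1; one esterification with 25 would then reach 26.
- In its favour: ring C, both stereocentres and the 3-O-gallate would come in one catalytic step. A2 is symmetric, so O1 and O5 need no differentiation and the 5-hydroxyl emerges free. No resolution is involved. On step economy this is clearly the better plan, about four steps in the longest line against thirteen.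
- Against it here: the dienophile is an enol ester, a weak donor, whereas quinone methides add readily only to electron-rich alkenes. The flavan regiochemistry depends on the aryl group of A3 outweighing the acyloxy group. A stepwise cationic pathway would pass through the same benzylic cation that threatens the chosen plan, and would lose the cis relation and probably the enantioselectivity. A3 must also be made and kept as the pure (Z) isomer under acid.
- Comparison: on structure, both plans solve the O5/O7 problem well, A1 by symmetry and 21 by construction; this point is equal. On mechanism, the alternative asks one unproven cycloaddition to set regiochemistry, relative and absolute configuration together. The chosen plan separates these tasks and sets configuration by a resolution and a substitution of known sense.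

Alternative 2: The cut is at C2–C3 and O1–C8a. Aldehyde 1 and diene A5 would combine under a chiral (salen)CrCl catalyst, and acid would then expel methanol to give the cis pyranone A4.
- In its favour: both stereocentres would be set cis, catalytically and in one step from the same aldehyde 1, with no loss of half the material. On this point it is better than the kinetic resolution of the chosen plan.
- Against it here: A4 contains none of ring A. A benzene ring with two differentiated oxygens would have to be annulated onto the enol ether double bond (the future C4a–C8a), and the C4 carbonyl would then have to be removed. Meanwhile C3 is alpha to a ketone and C2 is a beta-alkoxy carbon, so the cis pair can epimerise to trans by enolisation or by retro-oxa-Michael opening. The O5/O7 distinction is not addressed at all.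
- Comparison: mechanistically both key steps are cycloadditions, but here the cycloaddition makes the stereocentres and leaves the hard part of the skeleton undone. In the chosen plan the cycloaddition makes the hard part of the skeleton and creates no stereocentre. The step count would be well above that of the chosen plan.

Alternative 3: The cut is at O1–C8a only. The syn bromo alcohol A7 would cyclise with Pd(OAc)2, a hindered di-tert-butyl(biaryl)phosphine and Cs2CO3 to A6 with retention at C2; removal of the two methoxymethyl groups would give 24.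
- In its favour: no bond to C2 is made or broken, so ionisation at the benzylic carbon cannot erode the configuration. On this point it is safer than the Mitsunobu closure of the chosen plan. The syn diol behind A7 is the product of an asymmetric dihydroxylation of an (E)-1,3-diarylpropene, which is catalytic and loses no material; this is also better than a resolution. The cyclisation type is well established.
- Against it here: ring A of A7 must be bought or built with bromine, a methoxymethyl ether and a benzyl ether in a fixed pattern, so the O5/O7 problem moves into a multistep arene synthesis. The syn diol needs O3 protected while O2 stays free, which costs steps. The palladium alkoxide can undergo beta-hydride elimination to the ketone. The acetals must leave under acid from an acid-sensitive flavan.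
- Comparison: on structure, the chosen plan makes the three ring A oxygens different in the step that creates the ring, while this plan needs them different beforehand. On mechanism, reductive elimination at the aryl carbon is stereochemically safer than substitution at C2. On step economy the two are about equal.

Key step: step 9

Remarks on the chemistry (assumptions):
- The target is read as (2R,3R), the (−)-epicatechin series. The acyclic precursor 13 is therefore anti, (4R,5S), and ring closure must invert C2; the precursor and product structures of the key step are consistent with this and are used unchanged.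
- An ethynylsilane is the acetylene source, so its C-silyl group has to be removed (step 6) before the alkyne terminus can be oxidised.
- Acid 25 is a catalogue compound and is used as bought.

## Route

Step 1
Reactants: 1 3,4-bis(benzyloxy)benzaldehyde; 2 vinylmagnesium bromide
Product: 3 rac-1-[3,4-bis(benzyloxy)phenyl]prop-2-en-1-ol
Conditions: THF, −78 → 0 °C; aq. NH4Cl
Reagents that add atoms: none
Why: Grignard 1,2-addition to an aromatic aldehyde; the racemate is wanted because the next step resolves it, and a neutral work-up avoids allylic transposition of the electron-rich carbinol.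

Step 2
Reactants: 3 rac-1-[3,4-bis(benzyloxy)phenyl]prop-2-en-1-ol
Product: 4 (S)-[3,4-bis(benzyloxy)phenyl][(R)-oxiran-2-yl]methanol (erythro)
Conditions: Ti(OiPr)4 (0.2 equiv), L-(+)-DIPT (0.24 equiv), tBuOOH (0.55 equiv), 4 Å MS, CH2Cl2, −20 °C
Reagents that add atoms: tert-butyl hydroperoxide, CC(C)(C)OO
Why: Sharpless kinetic resolution: the titanium L-(+)-tartrate complex should epoxidise only the (R)-enantiomer of 3, on the face that gives the erythro epoxy alcohol, so the catalyst sets C2 by enantiomer selection and C3 by face selection (the carbinol descriptor changes from R to S only because oxiranyl outranks aryl). The (S)-enantiomer of 3 stays behind and is separated, and stopping short of half conversion keeps 4 enantiomerically pure.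

Step 3
Reactants: 4 (S)-[3,4-bis(benzyloxy)phenyl][(R)-oxiran-2-yl]methanol
Product: 5 triethyl{(S)-[3,4-bis(benzyloxy)phenyl][(R)-oxiran-2-yl]methoxy}silane
Conditions: Et3SiCl, imidazole, CH2Cl2, 0 °C
Reagents that add atoms: chlorotriethylsilane, CC[Si](Cl)(CC)CC
Why: Silylation of a secondary alcohol without strong base, so no Payne rearrangement of the epoxy alcohol; the triethylsilyl group is chosen because it is the most acid-labile of the three silyl groups that the route will carry.

Step 4
Reactants: 5 triethyl{(S)-[3,4-bis(benzyloxy)phenyl][(R)-oxiran-2-yl]methoxy}silane; 6 ethynyltrimethylsilane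
Product: 8 (1S,2R)-1-[3,4-bis(benzyloxy)phenyl]-1-(triethylsilyloxy)-5-(trimethylsilyl)pent-4-yn-2-ol, via lithium (trimethylsilyl)acetylide 7 (not isolated)
Conditions: 6, n-BuLi, THF, −78 °C; BF3·OEt2; then 5, −78 °C; aq. NH4Cl at −78 °C
Reagents that add atoms: none
Why: Yamaguchi–Hirao alkynylation: the BF3-activated terminal epoxide is opened at the CH2 carbon, which forms C4–C4a and leaves both stereocentres untouched. The resulting alkoxide is boron-bound and quenched cold, so the neighbouring silyl group should not migrate.

Step 5
Reactants: 8 (1S,2R)-1-[3,4-bis(benzyloxy)phenyl]-1-(triethylsilyloxy)-5-(trimethylsilyl)pent-4-yn-2-ol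
Product: 9 (1S,2R)-1-[3,4-bis(benzyloxy)phenyl]-2-(tert-butyldimethylsilyloxy)-1-(triethylsilyloxy)-5-(trimethylsilyl)pent-4-yne
Conditions: tBuMe2SiOTf, 2,6-lutidine, CH2Cl2, −78 → 0 °C
Reagents that add atoms: tert-butyldimethylsilyl trifluoromethanesulfonate, CC(C)(C)[Si](C)(C)OS(=O)(=O)C(F)(F)F
Why: Silyl triflate silylation of a hindered secondary alcohol under non-nucleophilic base; O3 now carries a group that survives the later removal of the triethylsilyl group and blocks O3 in the ring closure.

Step 6
Reactants: 9 (1S,2R)-1-[3,4-bis(benzyloxy)phenyl]-2-(tert-butyldimethylsilyloxy)-1-(triethylsilyloxy)-5-(trimethylsilyl)pent-4-yne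
Product: 10 (1S,2R)-1-[3,4-bis(benzyloxy)phenyl]-2-(tert-butyldimethylsilyloxy)-1-(triethylsilyloxy)pent-4-yne
Conditions: K2CO3, MeOH/THF, 0 °C → rt
Reagents that add atoms: none
Why: Methanolysis of the alkynyl C–Si bond; secondary triethylsilyl and tert-butyldimethylsilyl ethers are stable to carbonate in methanol over the short time needed.

Step 7
Reactants: 10 (1S,2R)-1-[3,4-bis(benzyloxy)phenyl]-2-(tert-butyldimethylsilyloxy)-1-(triethylsilyloxy)pent-4-yne
Product: 13 (4R,5S)-5-[3,4-bis(benzyloxy)phenyl]-4-(tert-butyldimethylsilyloxy)-5-(triethylsilyloxy)-1-(triisopropylsilyloxy)pent-1-yne, via lithium acetylide 11 (not isolated), via lithium ynolate 12 (not isolated)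
Conditions: LiN(SiMe3)2, THF, −78 °C; LiOOtBu (from tBuOOH and LiN(SiMe3)2, THF, −78 °C), −78 → 0 °C; iPr3SiOTf, −78 → 0 °C
Reagents that add atoms: tert-butyl hydroperoxide, CC(C)(C)OO; triisopropylsilyl trifluoromethanesulfonate, CC(C)[Si](C(C)C)(C(C)C)OS(=O)(=O)C(F)(F)F
Why: Julia oxidation of a lithium acetylide by lithium tert-butyl peroxide gives the ynolate, and the hard, bulky silyl triflate traps it on oxygen to give the siloxyalkyne. The amide base does not touch the silyl or benzyl ethers, and the triisopropylsilyl group makes the ynol ether stable enough to purify on base-washed silica.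

Step 8
Reactants: 14 3-ethoxycyclobut-2-en-1-one; 15 benzyl alcohol
Product: 16 3-(benzyloxy)cyclobut-2-en-1-one
Conditions: 15 (3 equiv), camphorsulfonic acid (5 mol%), toluene, 50 °C, reduced pressure (EtOH removed)
Reagents that add atoms: none
Why: Acid-catalysed exchange at the enol ether carbon of a vinylogous ester (addition–elimination), driven by removal of ethanol; the temperature is kept below that at which the cyclobutenone opens.

Step 9
Reactants: 13 (4R,5S)-5-[3,4-bis(benzyloxy)phenyl]-4-(tert-butyldimethylsilyloxy)-5-(triethylsilyloxy)-1-(triisopropylsilyloxy)pent-1-yne; 16 3-(benzyloxy)cyclobut-2-en-1-one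
Product: 21 5-(benzyloxy)-2-[(2R,3S)-3-[3,4-bis(benzyloxy)phenyl]-2-(tert-butyldimethylsilyloxy)-3-(triethylsilyloxy)propyl]-3-(triisopropylsilyloxy)phenol, via vinylketene 17 (not isolated), via vinylcyclobutenone 18 (not isolated), via dienylketene 19 (not isolated), via cyclohexadienone 20 (not isolated)
Conditions: toluene, 90 → 110 °C, Ar; 16 (1.3 equiv) added slowly
Reagents that add atoms: none
Why: Thermal four-electron conrotatory opening of 16 should give vinylketene 17, whose ketene C=C adds to the siloxyalkyne of 13 in a [2+2] cycloaddition to vinylcyclobutenone 18; a second four-electron opening gives dienylketene 19, which closes ring A by a six-electron disrotatory electrocyclisation (forming C8–C8a) to cyclohexadienone 20, and tautomerisation gives phenol 21. This is the Danheiser benzannulation in its siloxyalkyne form, and the closest known reaction type is the cyclobutenone–siloxyalkyne route to resorcinol monosilyl ethers. The only selectivity needed is regiochemical: the oxygen-free alkyne carbon C4a is the nucleophilic terminus and bonds to the ketene carbonyl carbon C8a, so C5 joins C6 and the phenol, the silyl ether and the benzyl ether end on C8a, C5 and C7. No stereocentre is formed, since the sp3 carbon of 18 is lost again, and C2 and C3, fully silylated and remote from the alkyne, are not touched by neutral heating. The benzyloxy group makes 16 a vinylogous ester that opens less readily than an alkylcyclobutenone, hence the higher temperature. Slow addition keeps the ketene concentration low, so that ketene dimerisation and O-acylation of the product phenol are held back.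

Step 10
Reactants: 21 5-(benzyloxy)-2-[(2R,3S)-3-[3,4-bis(benzyloxy)phenyl]-2-(tert-butyldimethylsilyloxy)-3-(triethylsilyloxy)propyl]-3-(triisopropylsilyloxy)phenol
Product: 22 (1S,2R)-1-[3,4-bis(benzyloxy)phenyl]-3-[4-(benzyloxy)-2-hydroxy-6-(triisopropylsilyloxy)phenyl]-2-(tert-butyldimethylsilyloxy)propan-1-ol
Conditions: pyridinium p-toluenesulfonate (0.2 equiv), MeOH/CH2Cl2, 0 °C
Reagents that add atoms: none
Why: Mild acid methanolysis removes a triethylsilyl ether much faster than a secondary tert-butyldimethylsilyl ether, and aryl silyl ethers resist acid; the weak acid and low temperature are chosen so that the benzylic C–O bond does not ionise.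

Step 11
Reactants: 22 (1S,2R)-1-[3,4-bis(benzyloxy)phenyl]-3-[4-(benzyloxy)-2-hydroxy-6-(triisopropylsilyloxy)phenyl]-2-(tert-butyldimethylsilyloxy)propan-1-ol
Product: 23 (2R,3R)-7-(benzyloxy)-2-[3,4-bis(benzyloxy)phenyl]-3-(tert-butyldimethylsilyloxy)-5-(triisopropylsilyloxy)chromane
Conditions: PPh3, DIAD, toluene (0.02 M), 0 °C → rt
Reagents that add atoms: none
Why: Intramolecular Mitsunobu etherification: the phenol protonates the betaine and displaces the benzylic oxyphosphonium group in a 6-exo-tet closure with inversion, turning (S)-C2 into (R)-C2 and the anti chain into the cis ring. O3 is silylated, so neither a five-membered ether nor an epoxide can form, and the non-polar solvent disfavours ionisation.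

Step 12
Reactants: 23 (2R,3R)-7-(benzyloxy)-2-[3,4-bis(benzyloxy)phenyl]-3-(tert-butyldimethylsilyloxy)-5-(triisopropylsilyloxy)chromane
Product: 24 (2R,3R)-7-(benzyloxy)-2-[3,4-bis(benzyloxy)phenyl]chromane-3,5-diol
Conditions: Bu4NF (3 equiv), THF, 0 °C → rt, Ar; aq. NH4Cl
Reagents that add atoms: none
Why: Fluoride cleaves the aryl and the alkyl silyl ether in one operation and frees exactly the two oxygens that will carry gallate; with ring B still benzylated there is no quinone methide path, so C2 cannot epimerise.

Step 13
Reactants: 24 (2R,3R)-7-(benzyloxy)-2-[3,4-bis(benzyloxy)phenyl]chromane-3,5-diol; 25 3,4,5-tris(benzyloxy)benzoic acid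
Product: 26 (2R,3R)-7-(benzyloxy)-2-[3,4-bis(benzyloxy)phenyl]chromane-3,5-diyl bis[3,4,5-tris(benzyloxy)benzoate]
Conditions: 25 (3 equiv), EDC·HCl, DMAP, CH2Cl2, 0 °C → rt
Reagents that add atoms: none
Why: Steglich esterification through the acylpyridinium ion acylates both the phenol and the hindered axial secondary alcohol; no stereocentre is involved and O7 is still a benzyl ether.

Step 14
Reactants: 26 (2R,3R)-7-(benzyloxy)-2-[3,4-bis(benzyloxy)phenyl]chromane-3,5-diyl bis[3,4,5-tris(benzyloxy)benzoate]
Product: 27 epicatechin 3,5-di-O-gallate, (2R,3R)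
Conditions: H2 (1 atm), Pd(OH)2/C, THF/EtOAc, rt; filtration under Ar
Reagents that add atoms: none
Why: Hydrogenolysis of the nine benzyl ethers under neutral conditions; the flavan C2–O bond is a dialkyl-type benzylic ether and is far slower to cleave than O-benzyl groups, and an aprotic solvent protects the aryl ester from alcoholysis.

## Compound list

1 | 3,4-bis(benzyloxy)benzaldehyde | O=Cc1ccc(OCc2ccccc2)c(OCc2ccccc2)c1 | starting material
2 | vinylmagnesium bromide | C=C[Mg]Br | starting material
3 | rac-1-[3,4-bis(benzyloxy)phenyl]prop-2-en-1-ol | OC(C=C)c1ccc(OCc2ccccc2)c(OCc2ccccc2)c1 | intermediate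
4 | (S)-[3,4-bis(benzyloxy)phenyl][(R)-oxiran-2-yl]methanol | O[C@@H](c1ccc(OCc2ccccc2)c(OCc2ccccc2)c1)[C@H]1CO1 | intermediate
5 | triethyl{(S)-[3,4-bis(benzyloxy)phenyl][(R)-oxiran-2-yl]methoxy}silane | CC[Si](CC)(CC)O[C@@H](c1ccc(OCc2ccccc2)c(OCc2ccccc2)c1)[C@H]1CO1 | intermediate
6 | ethynyltrimethylsilane | C#C[Si](C)(C)C | starting material
7 | lithium (trimethylsilyl)acetylide, formed in the flask | [Li]C#C[Si](C)(C)C | intermediate
8 | (1S,2R)-1-[3,4-bis(benzyloxy)phenyl]-1-(triethylsilyloxy)-5-(trimethylsilyl)pent-4-yn-2-ol | C[Si](C)(C)C#CC[C@@H](O)[C@H](c1ccc(OCc2ccccc2)c(OCc2ccccc2)c1)O[Si](CC)(CC)CC | intermediate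
9 | (1S,2R)-1-[3,4-bis(benzyloxy)phenyl]-2-(tert-butyldimethylsilyloxy)-1-(triethylsilyloxy)-5-(trimethylsilyl)pent-4-yne | C[Si](C)(C)C#CC[C@@H](O[Si](C)(C)C(C)(C)C)[C@H](c1ccc(OCc2ccccc2)c(OCc2ccccc2)c1)O[Si](CC)(CC)CC | intermediate
10 | (1S,2R)-1-[3,4-bis(benzyloxy)phenyl]-2-(tert-butyldimethylsilyloxy)-1-(triethylsilyloxy)pent-4-yne | C#CC[C@@H](O[Si](C)(C)C(C)(C)C)[C@H](c1ccc(OCc2ccccc2)c(OCc2ccccc2)c1)O[Si](CC)(CC)CC | intermediate
11 | lithium acetylide of 10, formed in the flask | [Li]C#CC[C@@H](O[Si](C)(C)C(C)(C)C)[C@H](c1ccc(OCc2ccccc2)c(OCc2ccccc2)c1)O[Si](CC)(CC)CC | intermediate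
12 | lithium ynolate, lithium (4R,5S)-5-[3,4-bis(benzyloxy)phenyl]-4-(tert-butyldimethylsilyloxy)-5-(triethylsilyloxy)pent-1-yn-1-olate, formed in the flask | [Li]OC#CC[C@@H](O[Si](C)(C)C(C)(C)C)[C@H](c1ccc(OCc2ccccc2)c(OCc2ccccc2)c1)O[Si](CC)(CC)CC | intermediate
13 | (4R,5S)-5-[3,4-bis(benzyloxy)phenyl]-4-(tert-butyldimethylsilyloxy)-5-(triethylsilyloxy)-1-(triisopropylsilyloxy)pent-1-yne | CC(C)[Si](C(C)C)(C(C)C)OC#CC[C@@H](O[Si](C)(C)C(C)(C)C)[C@H](c1ccc(OCc2ccccc2)c(OCc2ccccc2)c1)O[Si](CC)(CC)CC | intermediate
14 | 3-ethoxycyclobut-2-en-1-one | CCOC1=CC(=O)C1 | starting material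
15 | benzyl alcohol | OCc1ccccc1 | starting material
16 | 3-(benzyloxy)cyclobut-2-en-1-one | O=C1C=C(OCc2ccccc2)C1 | intermediate
17 | vinylketene, 3-(benzyloxy)buta-1,3-dien-1-one, formed in the flask | O=C=CC(=C)OCc1ccccc1 | intermediate
18 | vinylcyclobutenone, 4-[1-(benzyloxy)vinyl]-2-[(2R,3S)-3-[3,4-bis(benzyloxy)phenyl]-2-(tert-butyldimethylsilyloxy)-3-(triethylsilyloxy)propyl]-3-(triisopropylsilyloxy)cyclobut-2-en-1-one (either configuration at C4), formed in the flask | O=C1C(C[C@@H](O[Si](C)(C)C(C)(C)C)[C@H](c2ccc(OCc3ccccc3)c(OCc3ccccc3)c2)O[Si](CC)(CC)CC)=C(O[Si](C(C)C)(C(C)C)C(C)C)C1C(=C)OCc1ccccc1 | intermediate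
19 | dienylketene, 5-(benzyloxy)-2-[(2R,3S)-3-[3,4-bis(benzyloxy)phenyl]-2-(tert-butyldimethylsilyloxy)-3-(triethylsilyloxy)propyl]-3-(triisopropylsilyloxy)hexa-1,3,5-trien-1-one (ketene carbon and benzyloxyvinyl group cis on the central double bond), formed in the flask | O=C=C(C[C@@H](O[Si](C)(C)C(C)(C)C)[C@H](c1ccc(OCc2ccccc2)c(OCc2ccccc2)c1)O[Si](CC)(CC)CC)/C(O[Si](C(C)C)(C(C)C)C(C)C)=C\C(=C)OCc1ccccc1 | intermediate
20 | cyclohexadienone, 5-(benzyloxy)-2-[(2R,3S)-3-[3,4-bis(benzyloxy)phenyl]-2-(tert-butyldimethylsilyloxy)-3-(triethylsilyloxy)propyl]-3-(triisopropylsilyloxy)cyclohexa-2,4-dien-1-one, formed in the flask | O=C1CC(OCc2ccccc2)=CC(O[Si](C(C)C)(C(C)C)C(C)C)=C1C[C@@H](O[Si](C)(C)C(C)(C)C)[C@H](c1ccc(OCc2ccccc2)c(OCc2ccccc2)c1)O[Si](CC)(CC)CC | intermediate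
21 | 5-(benzyloxy)-2-[(2R,3S)-3-[3,4-bis(benzyloxy)phenyl]-2-(tert-butyldimethylsilyloxy)-3-(triethylsilyloxy)propyl]-3-(triisopropylsilyloxy)phenol | CC(C)[Si](C(C)C)(C(C)C)Oc1cc(OCc2ccccc2)cc(O)c1C[C@@H](O[Si](C)(C)C(C)(C)C)[C@H](c1ccc(OCc2ccccc2)c(OCc2ccccc2)c1)O[Si](CC)(CC)CC | intermediate
22 | (1S,2R)-1-[3,4-bis(benzyloxy)phenyl]-3-[4-(benzyloxy)-2-hydroxy-6-(triisopropylsilyloxy)phenyl]-2-(tert-butyldimethylsilyloxy)propan-1-ol | CC(C)[Si](C(C)C)(C(C)C)Oc1cc(OCc2ccccc2)cc(O)c1C[C@@H](O[Si](C)(C)C(C)(C)C)[C@H](c1ccc(OCc2ccccc2)c(OCc2ccccc2)c1)O | intermediate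
23 | (2R,3R)-7-(benzyloxy)-2-[3,4-bis(benzyloxy)phenyl]-3-(tert-butyldimethylsilyloxy)-5-(triisopropylsilyloxy)chromane | CC(C)[Si](C(C)C)(C(C)C)Oc1cc(OCc2ccccc2)cc2c1C[C@@H](O[Si](C)(C)C(C)(C)C)[C@@H](c1ccc(OCc3ccccc3)c(OCc3ccccc3)c1)O2 | intermediate
24 | (2R,3R)-7-(benzyloxy)-2-[3,4-bis(benzyloxy)phenyl]chromane-3,5-diol (7,3',4'-tri-O-benzylepicatechin) | Oc1cc(OCc2ccccc2)cc2c1C[C@@H](O)[C@@H](c1ccc(OCc3ccccc3)c(OCc3ccccc3)c1)O2 | intermediate
25 | 3,4,5-tris(benzyloxy)benzoic acid | OC(=O)c1cc(OCc2ccccc2)c(OCc2ccccc2)c(OCc2ccccc2)c1 | starting material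
26 | (2R,3R)-7-(benzyloxy)-2-[3,4-bis(benzyloxy)phenyl]chromane-3,5-diyl bis[3,4,5-tris(benzyloxy)benzoate] | O=C(Oc1cc(OCc2ccccc2)cc2c1C[C@@H](OC(=O)c1cc(OCc3ccccc3)c(OCc3ccccc3)c(OCc3ccccc3)c1)[C@@H](c1ccc(OCc3ccccc3)c(OCc3ccccc3)c1)O2)c1cc(OCc2ccccc2)c(OCc2ccccc2)c(OCc2ccccc2)c1 | intermediate
27 | epicatechin 3,5-di-O-gallate, (2R,3R) | O=C(Oc1cc(O)cc2c1C[C@@H](OC(=O)c1cc(O)c(O)c(O)c1)[C@@H](c1ccc(O)c(O)c1)O2)c1cc(O)c(O)c(O)c1 | target

## Step count and least certain steps

Total step count: 14. Longest linear sequence: 13 steps (steps 1–7 and 9–14, from 1 to 27); step 8 is a one-step branch.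

Step 9 (key step). The most likely failure is a mismatch of rates. The donor-stabilised cyclobutenone 16 may open too slowly at temperatures that 13 tolerates, so that 13 rearranges or the ketene, once formed, acylates the product phenol or dimerises instead of adding to the alkyne. The fallback makes the same vinylketene 17 at low temperature by elimination instead of by ring opening. It sets out from 13 and rejoins the route at 21, entering the cascade at 17. Trimethylphosphine-catalysed addition of 15 to ethyl but-2-ynoate should give ethyl (E)-3-(benzyloxy)but-2-enoate F1. Saponification with LiOH gives (E)-3-(benzyloxy)but-2-enoic acid F2. The neutral chloroenamine 1-chloro-N,N,2-trimethylprop-1-en-1-amine converts F2 into (E)-3-(benzyloxy)but-2-enoyl chloride F3 without acid that would attack the enol ether. Triethylamine added to F3 and 13 in toluene at 0 °C to rt effects 1,4-dehydrochlorination to 17, which is trapped by the siloxyalkyne as 18. Gentle warming (about 80 °C) then carries 18 through 19 and 20 to 21.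

Step 11. The most likely failure is ionisation of the benzylic oxyphosphonium intermediate, helped by the para oxygen of ring B. This would give loss of stereospecificity at C2 and drift towards the trans ring. The fallback no longer relies on a substitution at C2: it removes the stereocentre and sets it again by hydride delivery. It sets out from 22 and comes back at 23. MnO2 in CH2Cl2 oxidises the benzylic alcohol to (R)-1-[3,4-bis(benzyloxy)phenyl]-3-[4-(benzyloxy)-2-hydroxy-6-(triisopropylsilyloxy)phenyl]-2-(tert-butyldimethylsilyloxy)propan-1-one F4, which is in equilibrium with its cyclic hemiketal. Et3SiH with BF3·OEt2 in CH2Cl2 at −78 °C reduces the derived cyclic oxocarbenium ion. The silyloxy group on C3 should sit pseudoaxial to avoid the coplanar aryl group on C2, and hydride should enter anti to it, which puts the aryl group cis to the C3 oxygen as in 23.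

Step 8. The most likely failure is alcoholysis of the strained ring: benzyl alcohol adds to the carbonyl group and the four-membered ring cleaves to an open-chain acetoacetate-type ester, in competition with exchange at the enol ether carbon. The fallback separates removal of the ethyl group from introduction of the benzyl group. It sets out from 14 and comes back at 16. Dilute aqueous HCl hydrolyses 14 to cyclobutane-1,3-dione F5, and a Mitsunobu O-alkylation of this acidic enol with 15 (PPh3, DIAD, THF, 0 °C) gives 16.

Step 4. The most likely failures are ionisation of the benzylic silyl ether by the Lewis acid, or migration of the triethylsilyl group from O2 to the new alkoxide at O3 before the quench. The fallback brings in the two alkyne carbons without a Lewis acid and builds the triple bond afterwards. It sets out from 5 and comes back at 10. Copper-catalysed opening of the epoxide with 2 (CuI cat., THF, −30 °C) gives (1S,2R)-1-[3,4-bis(benzyloxy)phenyl]-1-(triethylsilyloxy)pent-4-en-2-ol F6. Silylation as in step 5 gives (1S,2R)-1-[3,4-bis(benzyloxy)phenyl]-2-(tert-butyldimethylsilyloxy)-1-(triethylsilyloxy)pent-4-ene F7. Cleavage of the alkene (OsO4 cat., NaIO4, 2,6-lutidine, dioxane/water) gives (3R,4S)-4-[3,4-bis(benzyloxy)phenyl]-3-(tert-butyldimethylsilyloxy)-4-(triethylsilyloxy)butanal F8. Ohira–Bestmann homologation with dimethyl (1-diazo-2-oxopropyl)phosphonate and K2CO3 in MeOH at 0 °C gives 10.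

## Further compounds

F1 | step 9 | ethyl (E)-3-(benzyloxy)but-2-enoate | CCOC(=O)/C=C(\C)OCc1ccccc1
F2 | step 9 | (E)-3-(benzyloxy)but-2-enoic acid | OC(=O)/C=C(\C)OCc1ccccc1
F3 | step 9 | (E)-3-(benzyloxy)but-2-enoyl chloride | ClC(=O)/C=C(\C)OCc1ccccc1
F4 | step 11 | (R)-1-[3,4-bis(benzyloxy)phenyl]-3-[4-(benzyloxy)-2-hydroxy-6-(triisopropylsilyloxy)phenyl]-2-(tert-butyldimethylsilyloxy)propan-1-one | CC(C)[Si](C(C)C)(C(C)C)Oc1cc(OCc2ccccc2)cc(O)c1C[C@@H](O[Si](C)(C)C(C)(C)C)C(=O)c1ccc(OCc2ccccc2)c(OCc2ccccc2)c1
F5 | step 8 | cyclobutane-1,3-dione | O=C1CC(=O)C1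
F6 | step 4 | (1S,2R)-1-[3,4-bis(benzyloxy)phenyl]-1-(triethylsilyloxy)pent-4-en-2-ol | C=CC[C@@H](O)[C@H](c1ccc(OCc2ccccc2)c(OCc2ccccc2)c1)O[Si](CC)(CC)CC
F7 | step 4 | (1S,2R)-1-[3,4-bis(benzyloxy)phenyl]-2-(tert-butyldimethylsilyloxy)-1-(triethylsilyloxy)pent-4-ene | C=CC[C@@H](O[Si](C)(C)C(C)(C)C)[C@H](c1ccc(OCc2ccccc2)c(OCc2ccccc2)c1)O[Si](CC)(CC)CC
F8 | step 4 | (3R,4S)-4-[3,4-bis(benzyloxy)phenyl]-3-(tert-butyldimethylsilyloxy)-4-(triethylsilyloxy)butanal | O=CC[C@@H](O[Si](C)(C)C(C)(C)C)[C@H](c1ccc(OCc2ccccc2)c(OCc2ccccc2)c1)O[Si](CC)(CC)CC
A1 | alternative 1 | (2R,3R)-7-(benzyloxy)-2-[3,4-bis(benzyloxy)phenyl]-5-hydroxychroman-3-yl 3,4,5-tris(benzyloxy)benzoate | Oc1cc(OCc2ccccc2)cc2c1C[C@@H](OC(=O)c1cc(OCc3ccccc3)c(OCc3ccccc3)c(OCc3ccccc3)c1)[C@@H](c1ccc(OCc3ccccc3)c(OCc3ccccc3)c1)O2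
A2 | alternative 1 | 5-(benzyloxy)-2-(hydroxymethyl)benzene-1,3-diol | OCc1c(O)cc(OCc2ccccc2)cc1O
A3 | alternative 1 | (Z)-2-[3,4-bis(benzyloxy)phenyl]ethenyl 3,4,5-tris(benzyloxy)benzoate | O=C(O/C=C\c1ccc(OCc2ccccc2)c(OCc2ccccc2)c1)c1cc(OCc2ccccc2)c(OCc2ccccc2)c(OCc2ccccc2)c1
A4 | alternative 2 | cis-(2R,3S)-2-[3,4-bis(benzyloxy)phenyl]-3-(tert-butyldimethylsilyloxy)-2,3-dihydro-4H-pyran-4-one | O=C1[C@@H](O[Si](C)(C)C(C)(C)C)[C@@H](c2ccc(OCc3ccccc3)c(OCc3ccccc3)c2)OC=C1
A5 | alternative 2 | (1E,3Z)-4-(tert-butyldimethylsilyloxy)-1-methoxy-3-(trimethylsilyloxy)buta-1,3-diene | CO/C=C/C(O[Si](C)(C)C)=C/O[Si](C)(C)C(C)(C)C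
A6 | alternative 3 | (2R,3R)-7-(benzyloxy)-2-[3,4-bis(benzyloxy)phenyl]-3,5-bis(methoxymethoxy)chromane | COCOc1cc(OCc3ccccc3)cc2c1C[C@@H](OCOC)[C@@H](c1ccc(OCc3ccccc3)c(OCc3ccccc3)c1)O2
A7 | alternative 3 | (1R,2R)-1-[3,4-bis(benzyloxy)phenyl]-3-[4-(benzyloxy)-2-bromo-6-(methoxymethoxy)phenyl]-2-(methoxymethoxy)propan-1-ol | COCOc1cc(OCc2ccccc2)cc(Br)c1C[C@@H](OCOC)[C@@H](c1ccc(OCc2ccccc2)c(OCc2ccccc2)c1)O
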